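**Retrosynthetic overview**

- Gardenin A is taken back, through C2=C3 dehydrogenation, C4 oxidation and desilylation, to a 4-silyloxy-5-hydroxyflavan. The strategy rests on ring A: C5–OH stands para to C8–OMe with methoxy groups on C6 and C7, so the four contiguous oxygenated carbons C5–C8 map onto the four carbons of a squarate ester.
- Ring A is disconnected at C5–C4a: thermal ring expansion of a 4-(dihydropyran-6-yl)-2,3,4-trimethoxycyclobutenone, whose enol ether double bond becomes C8a=C4a.
- The cyclobutenone is disconnected at C8–C8a: a C6-lithiated dihydropyran adds to dimethyl squarate and the carbinol is O-methylated. The C6 anion is made site-specifically (anomeric sulfone, then stannane, then tin–lithium exchange).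
- Ring C comes from a hetero-Diels–Alder reaction of 3,4,5-trimethoxybenzaldehyde (ring B, purchased) with a 1-methoxy-3-silyloxy diene. Ring order: ring B (bought), ring C (step 1), ring A (step 7).

Key step: step 7

Assumption: all intermediates are racemic and every stereocentre is removed before the target. SMILES show the expected 2,4-cis relative configuration as one enantiomer; unmarked centres are mixtures.

**Step 1**
Reactants: 1 3,4,5-trimethoxybenzaldehyde; 2 trans-1-methoxy-3-(trimethylsilyloxy)-1,3-butadiene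
Product: 4 rac-2-(3,4,5-trimethoxyphenyl)-2,3-dihydro-4H-pyran-4-one, via cycloadduct 3 (not isolated)
Conditions: ZnCl2 (cat.), THF, rt; then TFA (cat.), CH2Cl2, 0 °C, aqueous NaHCO3 work-up
Reagents that add atoms: none
Why: Lewis-acid-catalysed hetero-Diels–Alder reaction of an aromatic aldehyde with the 1-alkoxy-3-silyloxy diene is regioselective (aldehyde oxygen to the acetal carbon), and acid then eliminates methanol and cleaves the silyl enol ether to the vinylogous ester; the C2 stereocentre forms as a racemate.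

**Step 2**
Reactants: 4 rac-2-(3,4,5-trimethoxyphenyl)-2,3-dihydro-4H-pyran-4-one
Product: 5 rac-(2R,4R)-2-(3,4,5-trimethoxyphenyl)-3,4-dihydro-2H-pyran-4-ol (2,4-cis)
Conditions: NaBH4, CeCl3·7H2O, MeOH, −78 to −40 °C
Reagents that add atoms: none
Why: Luche reduction gives clean 1,2-reduction of the vinylogous ester, with axial hydride delivery to the half-chair expected to set C4 cis to the C2 aryl group (the configuration is of no consequence because C4 is oxidised in step 9).

**Step 3**
Reactants: 5 rac-(2R,4R)-2-(3,4,5-trimethoxyphenyl)-3,4-dihydro-2H-pyran-4-ol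
Product: 6 rac-(2R,4R)-4-(tert-butyldimethylsilyloxy)-2-(3,4,5-trimethoxyphenyl)-3,4-dihydro-2H-pyran (2,4-cis)
Conditions: TBSCl, imidazole, DMF, 0 °C to rt
Reagents that add atoms: tert-butyldimethylsilyl chloride (TBSCl), CC(C)(C)[Si](C)(C)Cl
Why: Imidazole-promoted silylation of a secondary allylic alcohol proceeds under basic conditions that spare the acid-labile enol ether, and no stereocentre is touched.

**Step 4**
Reactants: 6 rac-(2R,4R)-4-(tert-butyldimethylsilyloxy)-2-(3,4,5-trimethoxyphenyl)-3,4-dihydro-2H-pyran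
Product: 7 4,6-cis-4-(tert-butyldimethylsilyloxy)-2-(phenylsulfonyl)-6-(3,4,5-trimethoxyphenyl)tetrahydro-2H-pyran (racemic, mixture at C2)
Conditions: PhSO2H, CH2Cl2, 0 °C to rt
Reagents that add atoms: benzenesulfinic acid, O=S(O)c1ccccc1
Why: Markovnikov addition of a sulfinic acid to a cyclic enol ether (protonation at the β-carbon, sulfur attack on the oxocarbenium carbon) is the standard entry to 2-sulfonyl tetrahydropyrans, and the new anomeric centre, formed as a mixture, is destroyed in step 5.

**Step 5**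
Reactants: 7 4,6-cis-4-(tert-butyldimethylsilyloxy)-2-(phenylsulfonyl)-6-(3,4,5-trimethoxyphenyl)tetrahydro-2H-pyran
Product: 10 tributyl[rac-(2R,4R)-4-(tert-butyldimethylsilyloxy)-2-(3,4,5-trimethoxyphenyl)-3,4-dihydro-2H-pyran-6-yl]stannane, via lithiated sulfone 8 (not isolated), via stannyl sulfone 9 (not isolated)
Conditions: n-BuLi, THF, −78 °C; Bu3SnCl, −78 °C to rt; then iPr2NEt, CHCl3, 60 °C
Reagents that add atoms: tributyltin chloride, CCCC[Sn](Cl)(CCCC)CCCC
Why: The anomeric C–H flanked by sulfonyl and ring oxygen is by far the most acidic site, so deprotonation is site-specific where direct vinylic metalation of 6 would compete with the benzylic C2–H and the aryl C–H ortho to methoxy; stannylation and base-assisted loss of sulfinate (alkylation–elimination chemistry of 2-sulfonyl tetrahydropyrans) then give the vinylstannane, the double bond being possible only at C5=C6.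

**Step 6**
Reactants: 10 tributyl[rac-(2R,4R)-4-(tert-butyldimethylsilyloxy)-2-(3,4,5-trimethoxyphenyl)-3,4-dihydro-2H-pyran-6-yl]stannane; 11 dimethyl squarate (3,4-dimethoxycyclobut-3-ene-1,2-dione)
Product: 14 4-[cis-4-(tert-butyldimethylsilyloxy)-2-(3,4,5-trimethoxyphenyl)-3,4-dihydro-2H-pyran-6-yl]-2,3,4-trimethoxycyclobut-2-en-1-one (racemic, mixture at the cyclobutenone C4), via vinyllithium 12 (not isolated), via lithium alkoxide 13 (not isolated)
Conditions: n-BuLi, THF, −78 °C; cannulate into 11, THF, −78 °C; then MeOTf, −78 to 0 °C; NaHCO3 work-up, Et3N-deactivated silica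
Reagents that add atoms: methyl trifluoromethanesulfonate (MeOTf), COS(=O)(=O)C(F)(F)F
Why: Tin–lithium exchange delivers the α-alkoxyvinyllithium only at C6, 1,2-addition of organolithiums to a squarate ester carbonyl is the standard route to 4-hydroxycyclobutenones, and trapping the tertiary lithium alkoxide with methyl triflate fixes the future C8 oxygen as its methyl ether; the new quaternary centre forms unselectively and is erased in step 7.

**Step 7**
Reactants: 14 4-[cis-4-(tert-butyldimethylsilyloxy)-2-(3,4,5-trimethoxyphenyl)-3,4-dihydro-2H-pyran-6-yl]-2,3,4-trimethoxycyclobut-2-en-1-one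
Product: 17 rac-(2R,4R)-4-(tert-butyldimethylsilyloxy)-6,7,8-trimethoxy-2-(3,4,5-trimethoxyphenyl)chroman-5-ol (2,4-cis), via dienylketene 15 (not isolated), via cyclohexadienone 16 (not isolated)
Conditions: toluene (degassed, dilute), 110 °C, argon
Reagents that add atoms: none
Why: Heat cleaves the cyclobutenone C1–C4 bond in a conrotatory 4π electrocyclic opening to the (Z)-dienylketene 15, whose ketene carbon then bonds to the dihydropyran β-carbon (future C4a) in a disrotatory 6π electrocyclization, and cyclohexadienone 16 enolizes to the phenol. The closest known reaction type is the Moore thermal rearrangement of 4-alkenyl- and 4-aryl-4-alkoxycyclobutenones from squarate esters to hydroquinone monoethers. Ring A is closed by the 6π electrocyclization, which forms the C5–C4a bond. No new stereocentre survives, since C4a is sp3 only in 16 and becomes aromatic, while C2 and C4 are not involved. The step needs the alkenyl group to rotate inward toward the ketene, which the donor methoxy group on the same carbon secures by rotating outward. The oxygen pattern follows by construction (ketene oxygen to the free C5–OH, carbinol methyl ether to C8–OMe, squarate methoxy groups to C6 and C7), the O-methyl group also closes the furanone pathway open to free 4-hydroxy compounds, and the aprotic, degassed medium protects the ketene and the air-sensitive hydroquinone monoether.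

**Step 8**
Reactants: 17 rac-(2R,4R)-4-(tert-butyldimethylsilyloxy)-6,7,8-trimethoxy-2-(3,4,5-trimethoxyphenyl)chroman-5-ol
Product: 18 rac-(2R,4R)-6,7,8-trimethoxy-2-(3,4,5-trimethoxyphenyl)chroman-4,5-diol (2,4-cis)
Conditions: TBAF, AcOH, THF, 0 °C to rt, argon; used crude
Reagents that add atoms: none
Why: Fluoride-mediated desilylation, buffered with acetic acid so that the phenol stays protonated and the ionisable benzylic alcohol never meets strong acid; the stereocentres are unchanged.

**Step 9**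
Reactants: 18 rac-(2R,4R)-6,7,8-trimethoxy-2-(3,4,5-trimethoxyphenyl)chroman-4,5-diol
Product: 19 rac-5-hydroxy-6,7,8-trimethoxy-2-(3,4,5-trimethoxyphenyl)chroman-4-one
Conditions: MnO2 (activated, excess), CH2Cl2, rt
Reagents that add atoms: none
Why: MnO2 oxidation of a benzylic alcohol runs under neutral heterogeneous conditions without an O-activation that could ionise C4, ortho-hydroxybenzyl alcohols are typical substrates, and ring A has no free position for phenolic coupling; the C4 stereocentre is removed.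

**Step 10**
Reactants: 19 rac-5-hydroxy-6,7,8-trimethoxy-2-(3,4,5-trimethoxyphenyl)chroman-4-one
Product: 20 Gardenin A (5-hydroxy-6,7,8-trimethoxy-2-(3,4,5-trimethoxyphenyl)-4H-chromen-4-one)
Conditions: I2 (cat.), DMSO, 120 °C
Reagents that add atoms: none
Why: Iodine-catalysed dehydrogenation of a flavanone in DMSO (α-iodination at C3, loss of HI, reoxidation of HI by DMSO) is the standard flavanone-to-flavone conversion, C6 and C8 being blocked against nuclear iodination; the last stereocentre (C2) disappears.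

**Compound list**

1 | 3,4,5-trimethoxybenzaldehyde | COc1cc(C=O)cc(OC)c1OC | starting material
2 | trans-1-methoxy-3-(trimethylsilyloxy)-1,3-butadiene | CO/C=C/C(=C)O[Si](C)(C)C | starting material
3 | 2-methoxy-6-(3,4,5-trimethoxyphenyl)-4-(trimethylsilyloxy)-5,6-dihydro-2H-pyran (cycloadduct, mixture of isomers) | COC1C=C(O[Si](C)(C)C)CC(c2cc(OC)c(OC)c(OC)c2)O1 | intermediate
4 | rac-2-(3,4,5-trimethoxyphenyl)-2,3-dihydro-4H-pyran-4-one | O=C1C=CO[C@@H](c2cc(OC)c(OC)c(OC)c2)C1 | intermediate
5 | rac-(2R,4R)-2-(3,4,5-trimethoxyphenyl)-3,4-dihydro-2H-pyran-4-ol (cis) | O[C@H]1C=CO[C@@H](c2cc(OC)c(OC)c(OC)c2)C1 | intermediate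
6 | rac-(2R,4R)-4-(tert-butyldimethylsilyloxy)-2-(3,4,5-trimethoxyphenyl)-3,4-dihydro-2H-pyran (cis) | CC(C)(C)[Si](C)(C)O[C@H]1C=CO[C@@H](c2cc(OC)c(OC)c(OC)c2)C1 | intermediate
7 | 4,6-cis-4-(tert-butyldimethylsilyloxy)-2-(phenylsulfonyl)-6-(3,4,5-trimethoxyphenyl)tetrahydro-2H-pyran (mixture at C2) | CC(C)(C)[Si](C)(C)O[C@H]1CC(S(=O)(=O)c2ccccc2)O[C@@H](c2cc(OC)c(OC)c(OC)c2)C1 | intermediate
8 | 2-lithio derivative of sulfone 7 | CC(C)(C)[Si](C)(C)O[C@H]1CC([Li])(S(=O)(=O)c2ccccc2)O[C@@H](c2cc(OC)c(OC)c(OC)c2)C1 | intermediate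
9 | 2-(tributylstannyl) derivative of sulfone 7 | CC(C)(C)[Si](C)(C)O[C@H]1CC([Sn](CCCC)(CCCC)CCCC)(S(=O)(=O)c2ccccc2)O[C@@H](c2cc(OC)c(OC)c(OC)c2)C1 | intermediate
10 | tributyl[rac-(2R,4R)-4-(tert-butyldimethylsilyloxy)-2-(3,4,5-trimethoxyphenyl)-3,4-dihydro-2H-pyran-6-yl]stannane | CC(C)(C)[Si](C)(C)O[C@H]1C=C([Sn](CCCC)(CCCC)CCCC)O[C@@H](c2cc(OC)c(OC)c(OC)c2)C1 | intermediate
11 | dimethyl squarate | COC1=C(OC)C(=O)C1=O | starting material
12 | 6-lithio derivative of dihydropyran 6 | CC(C)(C)[Si](C)(C)O[C@H]1C=C([Li])O[C@@H](c2cc(OC)c(OC)c(OC)c2)C1 | intermediate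
13 | lithium 1-(dihydropyran-6-yl)-2,3-dimethoxy-4-oxocyclobut-2-en-1-olate (alkoxide of the squarate adduct) | CC(C)(C)[Si](C)(C)O[C@H]1C=C(C2(O[Li])C(OC)=C(OC)C2=O)O[C@@H](c3cc(OC)c(OC)c(OC)c3)C1 | intermediate
14 | 4-[cis-4-(tert-butyldimethylsilyloxy)-2-(3,4,5-trimethoxyphenyl)-3,4-dihydro-2H-pyran-6-yl]-2,3,4-trimethoxycyclobut-2-en-1-one (mixture at cyclobutenone C4) | CC(C)(C)[Si](C)(C)O[C@H]1C=C(C2(OC)C(OC)=C(OC)C2=O)O[C@@H](c3cc(OC)c(OC)c(OC)c3)C1 | intermediate
15 | (Z)-2,3,4-trimethoxy-4-(dihydropyran-6-yl)buta-1,3-dien-1-one (dienylketene) | CC(C)(C)[Si](C)(C)O[C@H]1C=C(/C(OC)=C(OC)\C(OC)=C=O)O[C@@H](c3cc(OC)c(OC)c(OC)c3)C1 | intermediate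
16 | 4-(tert-butyldimethylsilyloxy)-6,7,8-trimethoxy-2-(3,4,5-trimethoxyphenyl)-2,3,4,4a-tetrahydro-5H-chromen-5-one (cyclohexadienone) | CC(C)(C)[Si](C)(C)O[C@H]1C2C(=O)C(OC)=C(OC)C(OC)=C2O[C@@H](c3cc(OC)c(OC)c(OC)c3)C1 | intermediate
17 | rac-(2R,4R)-4-(tert-butyldimethylsilyloxy)-6,7,8-trimethoxy-2-(3,4,5-trimethoxyphenyl)chroman-5-ol (cis) | CC(C)(C)[Si](C)(C)O[C@H]1c2c(O)c(OC)c(OC)c(OC)c2O[C@@H](c3cc(OC)c(OC)c(OC)c3)C1 | intermediate
18 | rac-(2R,4R)-6,7,8-trimethoxy-2-(3,4,5-trimethoxyphenyl)chroman-4,5-diol (cis) | O[C@H]1c2c(O)c(OC)c(OC)c(OC)c2O[C@@H](c3cc(OC)c(OC)c(OC)c3)C1 | intermediate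
19 | rac-5-hydroxy-6,7,8-trimethoxy-2-(3,4,5-trimethoxyphenyl)chroman-4-one | O=C1c2c(O)c(OC)c(OC)c(OC)c2O[C@@H](c3cc(OC)c(OC)c(OC)c3)C1 | intermediate
20 | Gardenin A | COc1cc(-c2cc(=O)c3c(O)c(OC)c(OC)c(OC)c3o2)cc(OC)c1OC | target

**Step count**

Total steps: 10. Longest linear sequence: 10 steps (from 1).

**Steps most likely to fail**

1. Step 7 (ring expansion). The dienylketene may be diverted before it cyclizes (capture by adventitious nucleophiles, dimerisation). The product may lose silanol across the ortho-hydroxybenzyl silyl ether at the reaction temperature, or be oxidised by air to the quinone. Fallback: the ring expansion is run at the ketone oxidation level, setting out from 14. Buffered TBAF removes the silyl group to give the allylic alcohol 4-[cis-4-hydroxy-2-(3,4,5-trimethoxyphenyl)-3,4-dihydro-2H-pyran-6-yl]-2,3,4-trimethoxycyclobut-2-en-1-one F1. MnO2 oxidises it to the vinylogous ester 2,3,4-trimethoxy-4-[4-oxo-2-(3,4,5-trimethoxyphenyl)-3,4-dihydro-2H-pyran-6-yl]cyclobut-2-en-1-one F2. Thermolysis of F2 in toluene closes ring A onto the α-carbon of the vinylogous ester and gives the chelated 5-hydroxyflavanone directly, so the route is rejoined at 19. No benzylic silyl ether is present in this substrate and the later oxidation of a phenol-bearing alcohol is not needed.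

2. Step 9 (oxidation next to a free phenol). The electron-rich para-methoxyphenol ring may be over-oxidised to a quinone, or the benzylic alcohol may ionise to an ortho-quinone methide on the oxidant surface. Fallback: the phenol is masked before the alcohol is unveiled, setting out from 17. Benzylation (BnBr, K2CO3, DMF) gives rac-cis-5-benzyloxy-4-(tert-butyldimethylsilyloxy)-6,7,8-trimethoxy-2-(3,4,5-trimethoxyphenyl)chroman F3. TBAF gives rac-cis-5-benzyloxy-6,7,8-trimethoxy-2-(3,4,5-trimethoxyphenyl)chroman-4-ol F4. Dess–Martin periodinane with NaHCO3 gives rac-5-benzyloxy-6,7,8-trimethoxy-2-(3,4,5-trimethoxyphenyl)chroman-4-one F5. Hydrogenolysis (H2, Pd/C, EtOAc) frees the phenol and returns to the route at 19.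

3. Step 4 (sulfinic acid addition). Acid may trigger allylic displacement of the C4 silyloxy group (Ferrier-type rearrangement) or cleave the silyl ether, in place of clean Markovnikov addition. Fallback: the sulfone is installed in two stages with a neutral sulfur nucleophile, setting out from 6. Thiophenol with catalytic PPh3·HBr in CH2Cl2 adds across the enol ether to give 4,6-cis-4-(tert-butyldimethylsilyloxy)-2-(phenylthio)-6-(3,4,5-trimethoxyphenyl)tetrahydro-2H-pyran F6. Oxidation with mCPBA and NaHCO3 gives the sulfone and returns to the route at 7.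

**Further compounds**

F1 | step 7 | 4-[cis-4-hydroxy-2-(3,4,5-trimethoxyphenyl)-3,4-dihydro-2H-pyran-6-yl]-2,3,4-trimethoxycyclobut-2-en-1-one | O[C@H]1C=C(C2(OC)C(OC)=C(OC)C2=O)O[C@@H](c3cc(OC)c(OC)c(OC)c3)C1
F2 | step 7 | 2,3,4-trimethoxy-4-[4-oxo-2-(3,4,5-trimethoxyphenyl)-3,4-dihydro-2H-pyran-6-yl]cyclobut-2-en-1-one | O=C1C=C(C2(OC)C(OC)=C(OC)C2=O)O[C@@H](c3cc(OC)c(OC)c(OC)c3)C1
F3 | step 9 | rac-cis-5-benzyloxy-4-(tert-butyldimethylsilyloxy)-6,7,8-trimethoxy-2-(3,4,5-trimethoxyphenyl)chroman | CC(C)(C)[Si](C)(C)O[C@H]1c2c(OCc3ccccc3)c(OC)c(OC)c(OC)c2O[C@@H](c3cc(OC)c(OC)c(OC)c3)C1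
F4 | step 9 | rac-cis-5-benzyloxy-6,7,8-trimethoxy-2-(3,4,5-trimethoxyphenyl)chroman-4-ol | O[C@H]1c2c(OCc3ccccc3)c(OC)c(OC)c(OC)c2O[C@@H](c3cc(OC)c(OC)c(OC)c3)C1
F5 | step 9 | rac-5-benzyloxy-6,7,8-trimethoxy-2-(3,4,5-trimethoxyphenyl)chroman-4-one | O=C1c2c(OCc3ccccc3)c(OC)c(OC)c(OC)c2O[C@@H](c3cc(OC)c(OC)c(OC)c3)C1
F6 | step 4 | 4,6-cis-4-(tert-butyldimethylsilyloxy)-2-(phenylthio)-6-(3,4,5-trimethoxyphenyl)tetrahydro-2H-pyran | CC(C)(C)[Si](C)(C)O[C@H]1CC(Sc2ccccc2)O[C@@H](c2cc(OC)c(OC)c(OC)c2)C1
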